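**Retrosynthetic overview**
1. Target 17 ⇐ dioxanol acid 16: the C6–OMe peroxyketal by acid-catalysed methanolysis of the 1,2-dioxan-6-ol (thermodynamic control sets C6).
2. 16 ⇐ keto β-lactone 14 + H2O2: the 1,2-dioxane (C3–O–O bond) by SN2 attack of a hydroperoxide on the lactone C4 (inversion sets C3; the leaving acyloxy group becomes the CO2H).
3. 14 ⇐ keto epoxide 13 + CO: key step, carbonylative ring expansion of the oxirane to the oxetan-2-one (retention; brings in the carboxyl carbon).
4. 13 ⇐ C16 alkyllithium (from iodide 8) + chiral-pool lactone tosylate 10; 8 ⇐ 7-bromohept-1-ene + acrolein + CHI3 + 5-iodopent-1-yne (conjugate addition, Takai, Sonogashira).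
5. Ring order: oxirane (step 5) → oxetan-2-one (step 6) → 1,2-dioxane (step 7, the only ring of the target, formed last).

Assumption: locants follow the name of 17 (C3 = CH–O carbon bearing CH2CO2H, S; C6 = ketal carbon, R; OMe and CH2CO2H cis), and (5R)-5-(hydroxymethyl)oxolan-2-one 9 is taken as a catalogue chiral-pool compound.

**Step 1**
Reactants: 1 7-bromohept-1-ene; 2 acrolein
Product: 5 dec-9-enal, via hept-6-enylmagnesium bromide 3 (not isolated), via silyl enol ether 4 (not isolated)
Conditions: Mg, THF, 25 °C; then CuBr·SMe2 (5 mol%), Me3SiCl, DMPU, 2, −78 °C; 1 M HCl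
Reagents that add atoms: none
Why: Copper-catalysed, Me3SiCl-accelerated conjugate addition of the Grignard reagent to acrolein traps the enolate as silyl enol ether 4, which hydrolyses to the aldehyde on acidic work-up; no stereocentre is formed.

**Step 2**
Reactants: 5 dec-9-enal
Product: 6 (1E)-1-iodoundeca-1,10-diene
Conditions: CHI3, CrCl2, 1,4-dioxane–THF (6:1), 0 → 23 °C
Reagents that add atoms: iodoform, IC(I)I
Why: Takai olefination, in which the gem-dichromium reagent from CHI3 and CrCl2 adds to the aldehyde and eliminates to the E-vinyl iodide (E:Z about 10:1 in dioxane-rich solvent, minor Z isomer removed on AgNO3-impregnated silica), the isolated terminal alkene being inert.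

**Step 3**
Reactants: 6 (1E)-1-iodoundeca-1,10-diene; 7 5-iodopent-1-yne
Product: 8 (10E)-16-iodohexadeca-1,10-dien-12-yne
Conditions: PdCl2(PPh3)2 (2 mol%), CuI (4 mol%), i-Pr2NH, THF, 23 °C
Reagents that add atoms: none
Why: Sonogashira coupling, in which zerovalent palladium inserts into the C(sp2)–I bond far faster than into the primary C(sp3)–I bond and the alkene geometry is retained.

**Step 4**
Reactants: 9 (5R)-5-(hydroxymethyl)oxolan-2-one
Product: 10 [(2R)-5-oxooxolan-2-yl]methyl 4-methylbenzenesulfonate
Conditions: TsCl, pyridine, CH2Cl2, 0 °C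
Reagents that add atoms: 4-methylbenzenesulfonyl chloride, Cc1ccc(cc1)S(=O)(=O)Cl
Why: Sulfonylation of the primary alcohol, which leaves the chiral-pool stereocentre (R) untouched.

**Step 5**
Reactants: 8 (10E)-16-iodohexadeca-1,10-dien-12-yne; 10 [(2R)-5-oxooxolan-2-yl]methyl 4-methylbenzenesulfonate
Product: 13 (9E)-1-[(2R)-oxiran-2-yl]nonadeca-9,18-dien-7-yn-3-one, via alkyllithium 11 (not isolated), via lithium lactolate 12 (not isolated)
Conditions: 8, t-BuLi (2.0 equiv), Et2O–pentane, −78 °C; then 10, THF, −78 → 23 °C; aq. NH4Cl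
Reagents that add atoms: none
Why: Lithium–iodine exchange gives alkyllithium 11, which adds once to the lactone carbonyl (lactolate 12 is stable at −78 °C), and on warming 12 opens to the keto alkoxide that displaces the neighbouring tosylate (intramolecular Williamson epoxide closure), so the C–O stereocentre is carried over unchanged as 2R.

**Step 6**
Reactants: 13 (9E)-1-[(2R)-oxiran-2-yl]nonadeca-9,18-dien-7-yn-3-one
Product: 14 (4R)-4-[(9E)-3-oxononadeca-9,18-dien-7-yn-1-yl]oxetan-2-one
Conditions: [(salph)Al(THF)2][Co(CO)4] (2 mol%; salph = N,N′-bis(3,5-di-tert-butylsalicylidene)-1,2-phenylenediamine dianion), CO (60 bar), DME, 50 °C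
Reagents that add atoms: carbon monoxide, [C-]#[O+]
Why: Carbonylative ring expansion of an epoxide (the key step), in which [Co(CO)4]− opens the Lewis-acid-activated oxirane at the CH2 terminus, CO inserts into the Co–C bond and the aluminium alkoxide closes onto the cobalt acyl, so the three-membered ring grows to the β-lactone with the C–O stereocentre untouched (retention, 4R).

**Step 7**
Reactants: 14 (4R)-4-[(9E)-3-oxononadeca-9,18-dien-7-yn-1-yl]oxetan-2-one
Product: 17 2-[(3S,6R)-6-[(6E)-hexadeca-6,15-dien-4-yn-1-yl]-6-methoxy-1,2-dioxan-3-yl]acetic acid, via hydroperoxy hemiketal 15 (not isolated), via dioxanol acid 16 (not isolated)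
Conditions: H2O2 (anhydrous, in Et2O, 3 equiv), CF3CH2OH–CH2Cl2, 25–35 °C; then MeOH (excess), camphorsulfonic acid (5 mol%), 0 °C, 1–2 h; NaHCO3
Reagents that add atoms: hydrogen peroxide, OO; methanol, CO
Why: Proposed new method: H2O2 adds reversibly to the ketone and the OOH of hemiketal 15 attacks the lactone C4 in a neutral 6-exo-tet SN2 alkyl–oxygen cleavage (inversion, 4R → 3S; intermolecular H2O2 attack at C4 followed by hemiketalisation converges on the same 16), releasing the strained acyloxy group as the free CO2H and closing the 1,2-dioxane, after which acid-catalysed methanolysis through the peroxycarbenium ion sets C6 under thermodynamic control (axial anomeric OMe, both carbon substituents equatorial = 6R, cis); the closest known reaction types are the SN2 alkyl–oxygen opening of β-lactones by neutral or soft nucleophiles and the Lewis-acid opening of oxetanes by H2O2, neither shown for a hydroperoxide on a β-lactone.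

**Compound list**
1 | 7-bromohept-1-ene | C=CCCCCCBr | starting material
2 | acrolein (prop-2-enal) | C=CC=O | starting material
3 | hept-6-enylmagnesium bromide | C=CCCCCC[Mg]Br | intermediate
4 | trimethyl(deca-1,9-dien-1-yloxy)silane (E/Z mixture) | C=CCCCCCCC=CO[Si](C)(C)C | intermediate
5 | dec-9-enal | C=CCCCCCCCC=O | intermediate
6 | (1E)-1-iodoundeca-1,10-diene | C=CCCCCCCC/C=C/I | intermediate
7 | 5-iodopent-1-yne | C#CCCCI | starting material
8 | (10E)-16-iodohexadeca-1,10-dien-12-yne | C=CCCCCCCC/C=C/C#CCCCI | intermediate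
9 | (5R)-5-(hydroxymethyl)oxolan-2-one | OC[C@H]1CCC(=O)O1 | starting material
10 | [(2R)-5-oxooxolan-2-yl]methyl 4-methylbenzenesulfonate | Cc1ccc(cc1)S(=O)(=O)OC[C@H]1CCC(=O)O1 | intermediate
11 | [(6E)-hexadeca-6,15-dien-4-yn-1-yl]lithium | [Li]CCCC#C/C=C/CCCCCCCC=C | intermediate
12 | lithium (5R)-2-[(6E)-hexadeca-6,15-dien-4-yn-1-yl]-5-[(4-methylbenzenesulfonyloxy)methyl]oxolan-2-olate (anomer mixture) | [Li+].[O-]C1(CCCC#C/C=C/CCCCCCCC=C)CC[C@H](COS(=O)(=O)c2ccc(C)cc2)O1 | intermediate
13 | (9E)-1-[(2R)-oxiran-2-yl]nonadeca-9,18-dien-7-yn-3-one | C=CCCCCCCC/C=C/C#CCCCC(=O)CC[C@@H]1CO1 | intermediate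
14 | (4R)-4-[(9E)-3-oxononadeca-9,18-dien-7-yn-1-yl]oxetan-2-one | C=CCCCCCCC/C=C/C#CCCCC(=O)CC[C@@H]1CC(=O)O1 | intermediate
15 | (4R)-4-[(9E)-3-hydroperoxy-3-hydroxynonadeca-9,18-dien-7-yn-1-yl]oxetan-2-one | C=CCCCCCCC/C=C/C#CCCCC(O)(OO)CC[C@@H]1CC(=O)O1 | intermediate
16 | 2-[(3S)-6-[(6E)-hexadeca-6,15-dien-4-yn-1-yl]-6-hydroxy-1,2-dioxan-3-yl]acetic acid (C6 anomer mixture) | C=CCCCCCCC/C=C/C#CCCCC1(O)CC[C@@H](CC(=O)O)OO1 | intermediate
17 | 2-[(3S,6R)-6-[(6E)-hexadeca-6,15-dien-4-yn-1-yl]-6-methoxy-1,2-dioxan-3-yl]acetic acid (CNP0125368.1) | C=CCCCCCCC/C=C/C#CCCC[C@]1(OC)CC[C@@H](CC(=O)O)OO1 | target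

**Step count**
Total: 7 steps. Longest linear sequence: 6 steps (1, 2, 3, 5, 6, 7); step 4 is a one-step branch.

**Three steps most likely to fail**

The peroxidative lactone opening (step 7, the proposed new step). The risks are attack of H2O2 at the acyl carbon (a β-hydroxy peracid that would also epoxidise the alkenes), a slow neutral SN2 at the secondary C4, and partial Fischer esterification during ketalisation. The fallback uses known chemistry, sets out from 14 and comes back at 17. Acyl–oxygen methanolysis of 14 (K2CO3, MeOH, 0 °C) gives, with retention, methyl (3R,12E)-3-hydroxy-6-oxodocosa-12,21-dien-10-ynoate F3. Mesylation (MsCl, Et3N, CH2Cl2, −20 °C) gives methyl (3R,12E)-3-(methanesulfonyloxy)-6-oxodocosa-12,21-dien-10-ynoate F4. Perketalisation of the ketone (ethereal H2O2, MeOH, catalytic acid) gives methyl (3R,12E)-6-hydroperoxy-6-methoxy-3-(methanesulfonyloxy)docosa-12,21-dien-10-ynoate F5. Intramolecular alkylation of the hydroperoxide by the secondary mesylate (KOt-Bu, 18-crown-6, THF, 0 °C; inversion), followed by brief camphorsulfonic acid/MeOH equilibration, gives methyl 2-[(3S,6R)-6-[(6E)-hexadeca-6,15-dien-4-yn-1-yl]-6-methoxy-1,2-dioxan-3-yl]acetate F6. Saponification (LiOH, THF–H2O, 0 °C) then gives 17.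

The carbonylative ring expansion (step 6). The Lewis-acidic cation could make the γ-keto group attack the activated epoxide (bicyclic ketal), and the conjugated enyne is untested with [Co(CO)4]−. The fallback sets out from 13 and comes back at 14 without any epoxide carbonylation. Periodic acid cleavage of the epoxide (H5IO6, THF–H2O, 0 °C) gives (10E)-4-oxoicosa-10,19-dien-8-ynal F2. A catalytic asymmetric acyl halide–aldehyde cyclocondensation then rebuilds the lactone and its stereocentre: acetyl chloride, i-Pr2NEt, LiClO4, 10 mol% of the O-trimethylsilyl cinchona alkaloid, CH2Cl2–Et2O, −78 °C. Which pseudo-enantiomer (quinine- or quinidine-derived) gives the 4R lactone I have not fixed here; it must be confirmed on a model aldehyde.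

The one-flask lactone addition/epoxide closure (step 5). The risks are double addition once the ketone is unmasked, closure of lactolate 12 to a bicyclic ketal instead of the epoxide, and sluggish closure of the lithium alkoxide (finishing with K2CO3/MeOH would be the first remedy). The fallback sets out from 10 (with 11 made from 8 as before) and comes back at 13. LiN(OMe)Me (THF, −78 → 0 °C) opens the lactone at the acyl carbon and the released alkoxide closes onto the tosylate, giving N-methoxy-N-methyl-3-[(2R)-oxiran-2-yl]propanamide F1. Addition of 11 at −78 °C stops at the chelated tetrahedral intermediate and gives 13 on work-up.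

**Further compounds**
F1 | step 5 | N-methoxy-N-methyl-3-[(2R)-oxiran-2-yl]propanamide | CON(C)C(=O)CC[C@@H]1CO1
F2 | step 6 | (10E)-4-oxoicosa-10,19-dien-8-ynal | C=CCCCCCCC/C=C/C#CCCCC(=O)CCC=O
F3 | step 7 | methyl (3R,12E)-3-hydroxy-6-oxodocosa-12,21-dien-10-ynoate | C=CCCCCCCC/C=C/C#CCCCC(=O)CC[C@@H](O)CC(=O)OC
F4 | step 7 | methyl (3R,12E)-3-(methanesulfonyloxy)-6-oxodocosa-12,21-dien-10-ynoate | C=CCCCCCCC/C=C/C#CCCCC(=O)CC[C@@H](OS(C)(=O)=O)CC(=O)OC
F5 | step 7 | methyl (3R,12E)-6-hydroperoxy-6-methoxy-3-(methanesulfonyloxy)docosa-12,21-dien-10-ynoate | C=CCCCCCCC/C=C/C#CCCCC(OC)(OO)CC[C@@H](OS(C)(=O)=O)CC(=O)OC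
F6 | step 7 | methyl 2-[(3S,6R)-6-[(6E)-hexadeca-6,15-dien-4-yn-1-yl]-6-methoxy-1,2-dioxan-3-yl]acetate | C=CCCCCCCC/C=C/C#CCCC[C@]1(OC)CC[C@@H](CC(=O)OC)OO1
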